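The constants you start from are charges, and in this flask their ratios count turnovers. A turnover is one trip round the catalyst, and I assume it spends one reagent and one substrate.

in all of them: left-handed substrate 20 mM; right-handed substrate 20 mM; free catalyst 0.62 mM
- green: reagent 60 mM; the very flask that is asked about, followed so far
- flask: reagent 60.0 mM; time 3.0 min

green run (percent of the left-handed substrate and right-handed substrate together charged)

| time / s | right-handed substrate / % | left-handed substrate / % |
|---|---|---|
| 10.0 | 49.4 | 17.2 |
| 20.0 | 50.3 | 8.5 |
| 25.0 | 47.7 | 3.7 |
| 40.0 | 48.5 | 0 |

(standard deviation of a reading: 1 percentage point)

- free catalyst is single-handed; left-handed substrate and right-handed substrate are mirror images of each other, charged as a racemate, each of them at the stated concentration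
- the earlier runs were read with a standard deviation of 1 percentage point

- whether the excess of right-handed substrate over left-handed substrate among what is left of the two reaches 80% by 3.0 min (yes / no)
- the highest excess of right-handed substrate over left-handed substrate among what is left of the two up to 3.0 min

The bench rule of thumb sees 3.00 reagent per left-handed substrate, calls the left-handed substrate the limiting reagent and the reagent ample. In turnovers, 96.8 is the turnover budget, the reagent charged per catalyst charged, and clearing the left-handed substrate costs 32.3 of them.

You need less for an excess of 80%: [left-handed substrate] must fall to 0.111 of [right-handed substrate]. With the right-handed substrate staying near its charge, as the green readings show, that costs 28.7 turnovers. The rule has its border in a ratio: 29.6% of the budget must reach the catalyst, and the green readings follow the two substrates, not the reagent.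

The green run is this flask followed so far, so you can count on it directly. Counting each left-handed substrate lost as one turnover, its left-handed substrate readings give 26.8 turnovers at 20.0 s, short of the need, and 29.9 at 25.0 s, past it. Each reading carries a scatter of 1 point. My own reckoning is therefore yes, with the crossing between 20.0 s and 25.0 s, inside the 3.0 min allowed, and a top close to complete excess.

The forecast also says yes, with a top of 99.8%, holding that the excess “can only rise unless something regenerates the left-handed substrate”.

This flask gives yes and a top of >99.9%, crossing at 0.369 min with right-handed substrate at 49.2% of both substrates charged.

    2 reagent → homo dimer (k = 0.975 M⁻¹ s⁻¹)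
    free catalyst + right-handed substrate ⇌ catalyst intermediate B (K = 11.8 M⁻¹, k = 13200 M⁻¹ s⁻¹)
    reagent + catalyst intermediate B → free catalyst + right-handed product (k = 25.6 M⁻¹ s⁻¹)
    reagent → decomposition product (k = 3.99 × 10⁻⁴ s⁻¹)
    reagent + catalyst intermediate A → free catalyst + left-handed product (k = 64.9 M⁻¹ s⁻¹)
    free catalyst + left-handed substrate ⇌ catalyst intermediate A (K = 740 M⁻¹, k = 35400 M⁻¹ s⁻¹)

By 3.00 min the homo dimer stands at 18.2 mM, and at two reagent each it has taken 58.6 of the 96.8 turnovers' worth, more than the 35.0 that went through the catalyst. Of those, the left-handed product, at 50.0% of both substrates charged against 4.20% of right-handed product, stands for 32.3 turnovers, which is 33.4% of the budget and above the border of 29.6%.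

The data are simulated with constants of no real substance.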